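## Retrosynthetic overview

1. The acid is taken back to a silyl-protected allylic alcohol (late oxidation), and the C5 carbinol to a reagent-controlled hydroxylation of the C4 ketone enolate. Benzofuranone numbering is used: O1, C2, C3, C3a, C4 (C=O), C5, C6, C7, C7a; side chain C1′–C9′.
2. Structural feature: ring A (O1, C2, C3, C3a, C7a) with C7 and C4 attached is a 2-methyl-4,5-dihydrofuran-3-carboxylate (C7 = vinylogous methyl, C4 = ester carbon). Ring B therefore lacks only C5–C6, which an acrylate supplies through the C6–C7 (Michael) and C4–C5 (Dieckmann) bonds.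
3. Ring A comes from a terminal epoxide and methyl acetoacetate (acetyl lactone, then acyl-lactone rearrangement), so the O1–C7a bond exists before ring B is closed.
4. C2 is taken from methyl (S)-glycerate acetonide. C1′ is set by chelation-controlled addition of a homogeranyl-type Grignard reagent (seven steps from geranyl acetate) to the derived methyl ketone.
5. Order of ring formation: ring A (dihydrofuran) first, ring B (cyclohexenone) second.

Key step: step 14

Assumption: the degree of face selectivity of the 8,8-dichlorocamphor-derived sulfonyloxaziridine on the C4–C5 enolate is taken to parallel that on 1-tetralone enolates; both antipodes are available, so the reagent enantiomer is chosen to deliver (5R).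

## Route

Step 1
Reactants: 1 geranyl acetate
Product: 2 (2E,6E)-8-hydroxy-3,7-dimethylocta-2,6-dien-1-yl acetate
Conditions: SeO2 (cat.), t-BuOOH, salicylic acid (cat.), CH2Cl2, rt
Reagents that add atoms: selenium dioxide O=[Se]=O (oxygen carrier); tert-butyl hydroperoxide CC(C)(C)OO (terminal oxidant)
Why: SeO2 allylic oxidation (ene reaction, then [2,3]-sigmatropic shift) should attack the 6,7-alkene at its E-methyl group, because the 2,3-alkene is deactivated by the allylic acetate, giving the E-allylic alcohol.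

Step 2
Reactants: 2 (2E,6E)-8-hydroxy-3,7-dimethylocta-2,6-dien-1-yl acetate
Product: 3 (2E,6E)-8-[(tert-butyldiphenylsilyl)oxy]-3,7-dimethylocta-2,6-dien-1-yl acetate
Conditions: t-BuPh2SiCl, imidazole, DMF, rt
Reagents that add atoms: tert-butyl(chloro)diphenylsilane CC(C)(C)[Si](Cl)(c1ccccc1)c1ccccc1
Why: Standard silylation of a primary alcohol; the bulky silyl ether is chosen to survive the later Grignard, base and mild-acid steps.

Step 3
Reactants: 3 (2E,6E)-8-[(tert-butyldiphenylsilyl)oxy]-3,7-dimethylocta-2,6-dien-1-yl acetate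
Product: 4 (2E,6E)-8-[(tert-butyldiphenylsilyl)oxy]-3,7-dimethylocta-2,6-dien-1-ol
Conditions: K2CO3 (cat.), MeOH, rt
Reagents that add atoms: none
Why: Base-catalysed transesterification removes the acetate as methyl acetate and should leave the silyl ether untouched.

Step 4
Reactants: 4 (2E,6E)-8-[(tert-butyldiphenylsilyl)oxy]-3,7-dimethylocta-2,6-dien-1-ol
Product: 5 (2E,6E)-8-[(tert-butyldiphenylsilyl)oxy]-3,7-dimethylocta-2,6-dienal
Conditions: MnO2, CH2Cl2, rt
Reagents that add atoms: none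
Why: MnO2 oxidation is selective for the allylic alcohol and should keep the 2E geometry of the enal.

Step 5
Reactants: 5 (2E,6E)-8-[(tert-butyldiphenylsilyl)oxy]-3,7-dimethylocta-2,6-dienal
Product: 6 tert-butyl{[(2E,6E)-2,6-dimethylnona-2,6,8-trien-1-yl]oxy}diphenylsilane
Conditions: Ph3PCH3Br, n-BuLi, THF, 0 °C
Reagents that add atoms: methyltriphenylphosphonium bromide C[P+](c1ccccc1)(c1ccccc1)c1ccccc1.[Br-]
Why: Wittig methylenation of the enal gives the terminal 1,3-diene without touching the trisubstituted alkenes.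

Step 6
Reactants: 6 tert-butyl{[(2E,6E)-2,6-dimethylnona-2,6,8-trien-1-yl]oxy}diphenylsilane
Product: 8 (3E,7E)-9-[(tert-butyldiphenylsilyl)oxy]-4,8-dimethylnona-3,7-dien-1-ol, via B-alkyl-9-BBN adduct 7 (not isolated)
Conditions: 9-BBN, THF, 0 °C→rt; then NaOH, H2O2, 0 °C
Reagents that add atoms: hydrogen peroxide OO
Why: Hydroboration–oxidation with the bulky borane should take only the monosubstituted terminal alkene, anti-Markovnikov, and give the homoallylic alcohol.

Step 7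
Reactants: 8 (3E,7E)-9-[(tert-butyldiphenylsilyl)oxy]-4,8-dimethylnona-3,7-dien-1-ol
Product: 9 {[(2E,6E)-9-bromo-2,6-dimethylnona-2,6-dien-1-yl]oxy}(tert-butyl)diphenylsilane
Conditions: CBr4, PPh3, CH2Cl2, 0 °C
Reagents that add atoms: carbon tetrabromide BrC(Br)(Br)Br
Why: Appel bromination converts the primary alcohol to the bromide under neutral conditions that spare the alkenes and the silyl ether.

Step 8
Reactants: 10 methyl (4S)-2,2-dimethyl-1,3-dioxolane-4-carboxylate
Product: 12 1-[(4S)-2,2-dimethyl-1,3-dioxolan-4-yl]ethan-1-one, via Weinreb amide 11 (not isolated)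
Conditions: MeNH(OMe)·HCl, iPrMgCl, THF, −20 °C; then MeMgBr, −20→0 °C; NH4Cl (aq)
Reagents that add atoms: methylmagnesium bromide C[Mg]Br
Why: One-pot Weinreb ketone synthesis; the magnesium-chelated tetrahedral adduct prevents over-addition and keeps the α-stereocentre from enolising until work-up.

Step 9
Reactants: 9 {[(2E,6E)-9-bromo-2,6-dimethylnona-2,6-dien-1-yl]oxy}(tert-butyl)diphenylsilane; 12 1-[(4S)-2,2-dimethyl-1,3-dioxolan-4-yl]ethan-1-one
Product: 14 (2S,5E,9E)-11-[(tert-butyldiphenylsilyl)oxy]-2-[(4S)-2,2-dimethyl-1,3-dioxolan-4-yl]-6,10-dimethylundeca-5,9-dien-2-ol, via Grignard reagent 13 (not isolated)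
Conditions: Mg, THF, rt→40 °C; then 12, THF, −78 °C; NH4Cl (aq)
Reagents that add atoms: none
Why: Grignard addition under Cram chelate control: magnesium bridges the ketone oxygen and the α-oxygen of the dioxolane, the alkyl group attacks the face opposite the dioxolane CH2, and the (S)-carbinol (syn to the C4 oxygen) should result.

Step 10
Reactants: 14 (2S,5E,9E)-11-[(tert-butyldiphenylsilyl)oxy]-2-[(4S)-2,2-dimethyl-1,3-dioxolan-4-yl]-6,10-dimethylundeca-5,9-dien-2-ol
Product: 15 tert-butyl{[(2S,5E,9E)-11-[(tert-butyldiphenylsilyl)oxy]-2-[(4S)-2,2-dimethyl-1,3-dioxolan-4-yl]-6,10-dimethylundeca-5,9-dien-2-yl]oxy}dimethylsilane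
Conditions: t-BuMe2SiOTf, 2,6-lutidine, CH2Cl2, 0 °C→rt
Reagents that add atoms: tert-butyldimethylsilyl trifluoromethanesulfonate CC(C)(C)[Si](C)(C)OS(=O)(=O)C(F)(F)F
Why: Silyl triflate silylation is the standard way to cap a hindered tertiary alcohol, and the buffered conditions should leave the acetonide intact.

Step 11
Reactants: 15 tert-butyl{[(2S,5E,9E)-11-[(tert-butyldiphenylsilyl)oxy]-2-[(4S)-2,2-dimethyl-1,3-dioxolan-4-yl]-6,10-dimethylundeca-5,9-dien-2-yl]oxy}dimethylsilane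
Product: 16 (2S,3S,6E,10E)-3-[(tert-butyldimethylsilyl)oxy]-12-[(tert-butyldiphenylsilyl)oxy]-3,7,11-trimethyldodeca-6,10-diene-1,2-diol
Conditions: AcOH/H2O/THF (3:1:1), 45 °C
Reagents that add atoms: none
Why: Mild acid hydrolysis of the terminal acetonide; the tertiary tert-butyldimethylsilyl ether and the primary tert-butyldiphenylsilyl ether are stable to aqueous acetic acid.

Step 12
Reactants: 16 (2S,3S,6E,10E)-3-[(tert-butyldimethylsilyl)oxy]-12-[(tert-butyldiphenylsilyl)oxy]-3,7,11-trimethyldodeca-6,10-diene-1,2-diol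
Product: 18 tert-butyl{[(2S,5E,9E)-11-[(tert-butyldiphenylsilyl)oxy]-6,10-dimethyl-2-[(2S)-oxiran-2-yl]undeca-5,9-dien-2-yl]oxy}dimethylsilane, via primary tosylate 17 (not isolated)
Conditions: TsCl, Et3N, Bu2SnO (cat.), CH2Cl2, 0 °C→rt; then K2CO3, MeOH, 0 °C
Reagents that add atoms: none
Why: Tin-catalysed sulfonylation is selective for the primary hydroxyl, and the secondary oxygen then closes the epoxide (intramolecular Williamson reaction, 3-exo-tet) without breaking the C–O bond at the stereocentre; sulfonylating before base is added keeps the alkoxide too short-lived for silyl migration.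

Step 13
Reactants: 18 tert-butyl{[(2S,5E,9E)-11-[(tert-butyldiphenylsilyl)oxy]-6,10-dimethyl-2-[(2S)-oxiran-2-yl]undeca-5,9-dien-2-yl]oxy}dimethylsilane; 19 methyl acetoacetate
Product: 22 methyl (5S)-5-[(2S,5E,9E)-2-[(tert-butyldimethylsilyl)oxy]-11-[(tert-butyldiphenylsilyl)oxy]-6,10-dimethylundeca-5,9-dien-2-yl]-2-methyl-4,5-dihydrofuran-3-carboxylate, via hydroxy keto ester 20 (not isolated), via acetyl lactone 21 (not isolated)
Conditions: 19 (excess), NaOMe, MeOH, 55 °C; then HCl/MeOH (dilute, to pH 1), 0 °C→rt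
Reagents that add atoms: methanol CO
Why: The acetoacetate enolate opens the epoxide at its terminal carbon and the adduct lactonises; acidic methanol then brings about the Korte acyl-lactone rearrangement (methanolysis, attack of the secondary hydroxyl on the ketone, loss of water), which never breaks the C–O bond at the stereocentre.

Step 14
Reactants: 22 methyl (5S)-5-[(2S,5E,9E)-2-[(tert-butyldimethylsilyl)oxy]-11-[(tert-butyldiphenylsilyl)oxy]-6,10-dimethylundeca-5,9-dien-2-yl]-2-methyl-4,5-dihydrofuran-3-carboxylate; 23 allyl acrylate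
Product: 26 allyl (2S)-2-[(2S,5E,9E)-2-[(tert-butyldimethylsilyl)oxy]-11-[(tert-butyldiphenylsilyl)oxy]-6,10-dimethylundeca-5,9-dien-2-yl]-4-oxo-2,3,4,5,6,7-hexahydro-1-benzofuran-5-carboxylate (C5 epimers and enol), via lithium dienolate 24 (not isolated), via Michael adduct enolate 25 (not isolated)
Conditions: LiN(iPr)2 (1.1 equiv), THF, −78 °C; 23 (1.05 equiv, slow addition), −78→0 °C; NH4Cl (aq)
Reagents that add atoms: none
Why: LiN(iPr)2 removes a proton from the C7 methyl group, which is vinylogous to the ester through C7a=C3a, and the exocyclic γ-carbon of dienolate 24 adds to the β-carbon of allyl acrylate (C6–C7 bond). The allyl ester enolate 25 then attacks the ring ester carbon in a 6-exo-trig Dieckmann closure (C4–C5 bond), methoxide leaves, and deprotonation of the β-keto ester makes the sequence irreversible. The closest known reaction type is the Michael–Claisen annulation of γ-metalated β-alkoxy crotonates and of o-toluate anions (Staunton–Weinreb annulation) with unsaturated esters. No stereocentre is controlled: C5 forms as an enolisable mixture that is erased in step 15, and C2 and the side-chain carbinol are untouched. The step needs γ- rather than α-attack and one acrylate per dienolate; the ring oxygen puts the largest coefficient on the exocyclic carbon, α-attack would have to build a quaternary C3a and is reversible, and slow addition of one equivalent of acrylate at −78 °C before warming limits oligomerisation.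

Step 15
Reactants: 26 allyl (2S)-2-[(2S,5E,9E)-2-[(tert-butyldimethylsilyl)oxy]-11-[(tert-butyldiphenylsilyl)oxy]-6,10-dimethylundeca-5,9-dien-2-yl]-4-oxo-2,3,4,5,6,7-hexahydro-1-benzofuran-5-carboxylate
Product: 28 (2S)-2-[(2S,5E,9E)-2-[(tert-butyldimethylsilyl)oxy]-11-[(tert-butyldiphenylsilyl)oxy]-6,10-dimethylundeca-5,9-dien-2-yl]-3,5,6,7-tetrahydro-1-benzofuran-4(2H)-one, via keto acid 27 (not isolated)
Conditions: Pd(PPh3)4 (cat.), morpholine, THF, rt
Reagents that add atoms: none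
Why: Tsuji–Trost deallylation: zerovalent palladium ionises the allyl ester, morpholine traps the allyl group, and the β-keto acid loses CO2 under neutral conditions that spare both silyl ethers.

Step 16
Reactants: 28 (2S)-2-[(2S,5E,9E)-2-[(tert-butyldimethylsilyl)oxy]-11-[(tert-butyldiphenylsilyl)oxy]-6,10-dimethylundeca-5,9-dien-2-yl]-3,5,6,7-tetrahydro-1-benzofuran-4(2H)-one
Product: 30 (2S,5R)-2-[(2S,5E,9E)-2-[(tert-butyldimethylsilyl)oxy]-11-[(tert-butyldiphenylsilyl)oxy]-6,10-dimethylundeca-5,9-dien-2-yl]-5-hydroxy-3,5,6,7-tetrahydro-1-benzofuran-4(2H)-one, via sodium enolate 29 (not isolated)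
Conditions: NaN(SiMe3)2, THF, −78 °C; then [(8,8-dichlorocamphoryl)sulfonyl]oxaziridine (whichever enantiomer leads to the 5R ketol), −78 °C; NH4Cl (aq)
Reagents that add atoms: [(8,8-dichlorocamphoryl)sulfonyl]oxaziridine (one enantiomer, written without stereodescriptors) CC1(C)C2CCC13CS(=O)(=O)N4OC34C2(Cl)Cl
Why: Davis asymmetric enolate hydroxylation: kinetic deprotonation of the vinylogous ester at C5 gives the cross-conjugated enolate, and the chiral oxaziridine transfers oxygen to one face under reagent control, because C2 is too remote to direct, which should set (5R).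

Step 17
Reactants: 30 (2S,5R)-2-[(2S,5E,9E)-2-[(tert-butyldimethylsilyl)oxy]-11-[(tert-butyldiphenylsilyl)oxy]-6,10-dimethylundeca-5,9-dien-2-yl]-5-hydroxy-3,5,6,7-tetrahydro-1-benzofuran-4(2H)-one
Product: 31 (2S,5R)-2-[(2S,5E,9E)-2,11-dihydroxy-6,10-dimethylundeca-5,9-dien-2-yl]-5-hydroxy-3,5,6,7-tetrahydro-1-benzofuran-4(2H)-one
Conditions: HF·pyridine, pyridine, THF, 0 °C→rt
Reagents that add atoms: none
Why: Buffered fluoride desilylation removes both silyl ethers without the basic conditions that could epimerise the α-hydroxy ketone at C5.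

Step 18
Reactants: 31 (2S,5R)-2-[(2S,5E,9E)-2,11-dihydroxy-6,10-dimethylundeca-5,9-dien-2-yl]-5-hydroxy-3,5,6,7-tetrahydro-1-benzofuran-4(2H)-one
Product: 32 (2E,6E,10S)-10-hydroxy-10-[(2S,5R)-5-hydroxy-4-oxo-2,3,4,5,6,7-hexahydro-1-benzofuran-2-yl]-2,6-dimethylundeca-2,6-dienal
Conditions: TEMPO (cat.), PhI(OAc)2, CH2Cl2, rt
Reagents that add atoms: none
Why: The oxoammonium oxidation is selective for the unhindered primary allylic alcohol over the secondary ketol and the tertiary alcohol, and it stops at the aldehyde in the absence of water.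

Step 19
Reactants: 32 (2E,6E,10S)-10-hydroxy-10-[(2S,5R)-5-hydroxy-4-oxo-2,3,4,5,6,7-hexahydro-1-benzofuran-2-yl]-2,6-dimethylundeca-2,6-dienal
Product: 33 (2E,6E,10S)-10-hydroxy-10-[(2S,5R)-5-hydroxy-4-oxo-2,3,4,5,6,7-hexahydro-1-benzofuran-2-yl]-2,6-dimethylundeca-2,6-dienoic acid (CNP0117600.1)
Conditions: NaClO2, NaH2PO4, 2-methyl-2-butene, t-BuOH/H2O, 0 °C→rt
Reagents that add atoms: sodium chlorite [Na+].[O-]Cl=O
Why: Pinnick oxidation converts the enal to the acid under buffered conditions, with 2-methyl-2-butene scavenging hypochlorite so that the alkenes, the enol ether and the ketol should survive.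

## Compound list

1 | geranyl acetate, (2E)-3,7-dimethylocta-2,6-dien-1-yl acetate | C/C(=C\COC(C)=O)CCC=C(C)C | starting material
2 | (2E,6E)-8-hydroxy-3,7-dimethylocta-2,6-dien-1-yl acetate | C/C(=C\COC(C)=O)CC/C=C(\C)CO | intermediate
3 | (2E,6E)-8-[(tert-butyldiphenylsilyl)oxy]-3,7-dimethylocta-2,6-dien-1-yl acetate | C/C(=C\COC(C)=O)CC/C=C(\C)CO[Si](c1ccccc1)(c1ccccc1)C(C)(C)C | intermediate
4 | (2E,6E)-8-[(tert-butyldiphenylsilyl)oxy]-3,7-dimethylocta-2,6-dien-1-ol | C/C(=C\CO)CC/C=C(\C)CO[Si](c1ccccc1)(c1ccccc1)C(C)(C)C | intermediate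
5 | (2E,6E)-8-[(tert-butyldiphenylsilyl)oxy]-3,7-dimethylocta-2,6-dienal | C/C(=C\C=O)CC/C=C(\C)CO[Si](c1ccccc1)(c1ccccc1)C(C)(C)C | intermediate
6 | tert-butyl{[(2E,6E)-2,6-dimethylnona-2,6,8-trien-1-yl]oxy}diphenylsilane | C/C(=C\C=C)CC/C=C(\C)CO[Si](c1ccccc1)(c1ccccc1)C(C)(C)C | intermediate
7 | 9-[(3E,7E)-9-[(tert-butyldiphenylsilyl)oxy]-4,8-dimethylnona-3,7-dien-1-yl]-9-borabicyclo[3.3.1]nonane (not isolated) | C/C(=C\CCB1C2CCCC1CCC2)CC/C=C(\C)CO[Si](c1ccccc1)(c1ccccc1)C(C)(C)C | intermediate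
8 | (3E,7E)-9-[(tert-butyldiphenylsilyl)oxy]-4,8-dimethylnona-3,7-dien-1-ol | C/C(=C\CCO)CC/C=C(\C)CO[Si](c1ccccc1)(c1ccccc1)C(C)(C)C | intermediate
9 | {[(2E,6E)-9-bromo-2,6-dimethylnona-2,6-dien-1-yl]oxy}(tert-butyl)diphenylsilane | C/C(=C\CCBr)CC/C=C(\C)CO[Si](c1ccccc1)(c1ccccc1)C(C)(C)C | intermediate
10 | methyl (4S)-2,2-dimethyl-1,3-dioxolane-4-carboxylate | COC(=O)[C@@H]1COC(C)(C)O1 | starting material
11 | (4S)-N-methoxy-N,2,2-trimethyl-1,3-dioxolane-4-carboxamide (Weinreb amide, not isolated) | CON(C)C(=O)[C@@H]1COC(C)(C)O1 | intermediate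
12 | 1-[(4S)-2,2-dimethyl-1,3-dioxolan-4-yl]ethan-1-one | CC(=O)[C@@H]1COC(C)(C)O1 | intermediate
13 | [(3E,7E)-9-[(tert-butyldiphenylsilyl)oxy]-4,8-dimethylnona-3,7-dien-1-yl]magnesium bromide (not isolated) | C/C(=C\CC[Mg]Br)CC/C=C(\C)CO[Si](c1ccccc1)(c1ccccc1)C(C)(C)C | intermediate
14 | (2S,5E,9E)-11-[(tert-butyldiphenylsilyl)oxy]-2-[(4S)-2,2-dimethyl-1,3-dioxolan-4-yl]-6,10-dimethylundeca-5,9-dien-2-ol | C/C(=C\CC[C@](C)(O)[C@@H]1COC(C)(C)O1)CC/C=C(\C)CO[Si](c1ccccc1)(c1ccccc1)C(C)(C)C | intermediate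
15 | tert-butyl{[(2S,5E,9E)-11-[(tert-butyldiphenylsilyl)oxy]-2-[(4S)-2,2-dimethyl-1,3-dioxolan-4-yl]-6,10-dimethylundeca-5,9-dien-2-yl]oxy}dimethylsilane | C/C(=C\CC[C@](C)(O[Si](C)(C)C(C)(C)C)[C@@H]1COC(C)(C)O1)CC/C=C(\C)CO[Si](c1ccccc1)(c1ccccc1)C(C)(C)C | intermediate
16 | (2S,3S,6E,10E)-3-[(tert-butyldimethylsilyl)oxy]-12-[(tert-butyldiphenylsilyl)oxy]-3,7,11-trimethyldodeca-6,10-diene-1,2-diol | C/C(=C\CC[C@](C)(O[Si](C)(C)C(C)(C)C)[C@@H](O)CO)CC/C=C(\C)CO[Si](c1ccccc1)(c1ccccc1)C(C)(C)C | intermediate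
17 | (2S,3S,6E,10E)-3-[(tert-butyldimethylsilyl)oxy]-12-[(tert-butyldiphenylsilyl)oxy]-2-hydroxy-3,7,11-trimethyldodeca-6,10-dien-1-yl 4-methylbenzenesulfonate (not isolated) | C/C(=C\CC[C@](C)(O[Si](C)(C)C(C)(C)C)[C@@H](O)COS(=O)(=O)c1ccc(C)cc1)CC/C=C(\C)CO[Si](c1ccccc1)(c1ccccc1)C(C)(C)C | intermediate
18 | tert-butyl{[(2S,5E,9E)-11-[(tert-butyldiphenylsilyl)oxy]-6,10-dimethyl-2-[(2S)-oxiran-2-yl]undeca-5,9-dien-2-yl]oxy}dimethylsilane | C/C(=C\CC[C@](C)(O[Si](C)(C)C(C)(C)C)[C@@H]1CO1)CC/C=C(\C)CO[Si](c1ccccc1)(c1ccccc1)C(C)(C)C | intermediate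
19 | methyl acetoacetate | COC(=O)CC(C)=O | starting material
20 | methyl (4S,5S,8E,12E)-2-acetyl-5-[(tert-butyldimethylsilyl)oxy]-14-[(tert-butyldiphenylsilyl)oxy]-4-hydroxy-5,9,13-trimethyltetradeca-8,12-dienoate (C2 epimers, not isolated) | C/C(=C\CC[C@](C)(O[Si](C)(C)C(C)(C)C)[C@@H](O)CC(C(C)=O)C(=O)OC)CC/C=C(\C)CO[Si](c1ccccc1)(c1ccccc1)C(C)(C)C | intermediate
21 | (5S)-3-acetyl-5-[(2S,5E,9E)-2-[(tert-butyldimethylsilyl)oxy]-11-[(tert-butyldiphenylsilyl)oxy]-6,10-dimethylundeca-5,9-dien-2-yl]oxolan-2-one (C3 epimers, not isolated) | C/C(=C\CC[C@](C)(O[Si](C)(C)C(C)(C)C)[C@@H]1CC(C(C)=O)C(=O)O1)CC/C=C(\C)CO[Si](c1ccccc1)(c1ccccc1)C(C)(C)C | intermediate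
22 | methyl (5S)-5-[(2S,5E,9E)-2-[(tert-butyldimethylsilyl)oxy]-11-[(tert-butyldiphenylsilyl)oxy]-6,10-dimethylundeca-5,9-dien-2-yl]-2-methyl-4,5-dihydrofuran-3-carboxylate | C/C(=C\CC[C@](C)(O[Si](C)(C)C(C)(C)C)[C@@H]1CC(C(=O)OC)=C(C)O1)CC/C=C(\C)CO[Si](c1ccccc1)(c1ccccc1)C(C)(C)C | intermediate
23 | allyl acrylate | C=CC(=O)OCC=C | starting material
24 | lithium dienolate of 22 (exocyclic methylene, lithium ketene acetal; not isolated) | C/C(=C\CC[C@](C)(O[Si](C)(C)C(C)(C)C)[C@@H]1CC(=C(OC)O[Li])C(=C)O1)CC/C=C(\C)CO[Si](c1ccccc1)(c1ccccc1)C(C)(C)C | intermediate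
25 | lithium enolate of the allyl ester formed by Michael addition at C7 (not isolated) | C/C(=C\CC[C@](C)(O[Si](C)(C)C(C)(C)C)[C@@H]1CC(C(=O)OC)=C(CCC=C(O[Li])OCC=C)O1)CC/C=C(\C)CO[Si](c1ccccc1)(c1ccccc1)C(C)(C)C | intermediate
26 | allyl (2S)-2-[(2S,5E,9E)-2-[(tert-butyldimethylsilyl)oxy]-11-[(tert-butyldiphenylsilyl)oxy]-6,10-dimethylundeca-5,9-dien-2-yl]-4-oxo-2,3,4,5,6,7-hexahydro-1-benzofuran-5-carboxylate (C5 epimers and enol) | C/C(=C\CC[C@](C)(O[Si](C)(C)C(C)(C)C)[C@@H]1CC2=C(CCC(C(=O)OCC=C)C2=O)O1)CC/C=C(\C)CO[Si](c1ccccc1)(c1ccccc1)C(C)(C)C | intermediate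
27 | (2S)-2-[(2S,5E,9E)-2-[(tert-butyldimethylsilyl)oxy]-11-[(tert-butyldiphenylsilyl)oxy]-6,10-dimethylundeca-5,9-dien-2-yl]-4-oxo-2,3,4,5,6,7-hexahydro-1-benzofuran-5-carboxylic acid (not isolated) | C/C(=C\CC[C@](C)(O[Si](C)(C)C(C)(C)C)[C@@H]1CC2=C(CCC(C(=O)O)C2=O)O1)CC/C=C(\C)CO[Si](c1ccccc1)(c1ccccc1)C(C)(C)C | intermediate
28 | (2S)-2-[(2S,5E,9E)-2-[(tert-butyldimethylsilyl)oxy]-11-[(tert-butyldiphenylsilyl)oxy]-6,10-dimethylundeca-5,9-dien-2-yl]-3,5,6,7-tetrahydro-1-benzofuran-4(2H)-one | C/C(=C\CC[C@](C)(O[Si](C)(C)C(C)(C)C)[C@@H]1CC2=C(CCCC2=O)O1)CC/C=C(\C)CO[Si](c1ccccc1)(c1ccccc1)C(C)(C)C | intermediate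
29 | sodium C4–C5 enolate of 28 (not isolated) | C/C(=C\CC[C@](C)(O[Si](C)(C)C(C)(C)C)[C@@H]1CC2=C(CCC=C2O[Na])O1)CC/C=C(\C)CO[Si](c1ccccc1)(c1ccccc1)C(C)(C)C | intermediate
30 | (2S,5R)-2-[(2S,5E,9E)-2-[(tert-butyldimethylsilyl)oxy]-11-[(tert-butyldiphenylsilyl)oxy]-6,10-dimethylundeca-5,9-dien-2-yl]-5-hydroxy-3,5,6,7-tetrahydro-1-benzofuran-4(2H)-one | C/C(=C\CC[C@](C)(O[Si](C)(C)C(C)(C)C)[C@@H]1CC2=C(CC[C@@H](O)C2=O)O1)CC/C=C(\C)CO[Si](c1ccccc1)(c1ccccc1)C(C)(C)C | intermediate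
31 | (2S,5R)-2-[(2S,5E,9E)-2,11-dihydroxy-6,10-dimethylundeca-5,9-dien-2-yl]-5-hydroxy-3,5,6,7-tetrahydro-1-benzofuran-4(2H)-one | C/C(=C\CC[C@](C)(O)[C@@H]1CC2=C(CC[C@@H](O)C2=O)O1)CC/C=C(\C)CO | intermediate
32 | (2E,6E,10S)-10-hydroxy-10-[(2S,5R)-5-hydroxy-4-oxo-2,3,4,5,6,7-hexahydro-1-benzofuran-2-yl]-2,6-dimethylundeca-2,6-dienal | C/C(=C\CC[C@](C)(O)[C@@H]1CC2=C(CC[C@@H](O)C2=O)O1)CC/C=C(\C)C=O | intermediate
33 | (2E,6E,10S)-10-hydroxy-10-[(2S,5R)-5-hydroxy-4-oxo-2,3,4,5,6,7-hexahydro-1-benzofuran-2-yl]-2,6-dimethylundeca-2,6-dienoic acid | C/C(=C\CC[C@](C)(O)[C@@H]1CC2=C(CC[C@@H](O)C2=O)O1)CC/C=C(\C)C(=O)O | target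

## Step count and risks

Total step count: 19. Longest linear sequence: 18 (steps 1–7 and 9–19); step 8 is the one-step branch.

Steps most likely to fail:

Step 14 (Michael–Dieckmann annulation). Anionic oligomerisation of allyl acrylate may outrun the Dieckmann closure, the dienolate may add through its α-carbon, or released methoxide may exchange the allyl ester. Fallback, setting out from 22 and returning at 26: 22 is deprotonated with LiN(iPr)2 and trapped with Me3SiCl as the silyl ketene acetal F1, an exocyclic s-cis 1,1,3-trioxygenated diene of the Brassard type. Thermal Diels–Alder reaction of F1 with allyl acrylate 23 in toluene should give the cycloadduct F2 with the same regiochemistry (unsubstituted diene terminus to the acrylate β-carbon). Dilute acid on work-up collapses the mixed silyl methyl ketal of F2 to the C4 ketone, which is 26; the neutral, pericyclic pathway avoids free ester enolates altogether.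

Step 16 (asymmetric hydroxylation). Facial selectivity of oxygen transfer to an enolate that lacks a C5 substituent may be poor, and part of the deprotonation may go to C7. Fallback, setting out from 28 and returning at 30: the sodium enolate of 28 is hydroxylated with racemic 2-(phenylsulfonyl)-3-phenyloxaziridine to give the ketol as a mixture of C5 epimers F3. Acylation with vinyl acetate and Burkholderia cepacia lipase is expected, by the Kazlauskas rule, to acetylate the (5R)-epimer preferentially, giving the acetate F4, which is separated from the unreacted (5S)-alcohol F5 by chromatography. Lipase-mediated hydrolysis of F4 in phosphate buffer then gives 30 without base, so C5 is not epimerised; F5 is set aside.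

Step 13 (epoxide opening and acyl-lactone rearrangement). Opening of the epoxide beside the quaternary silyloxy carbon may be slow, the transient secondary alkoxide may take over the neighbouring silyl group, and the acidic methanol may erode the silyl ethers. Fallback, setting out from 16 and returning at 22: the primary hydroxyl of 16 is exchanged for iodide (I2, PPh3, imidazole) to give the iodohydrin F6, and the secondary hydroxyl is capped (Et3SiCl, imidazole) as the triethylsilyl ether F7. The sodium enolate of methyl acetoacetate 19 (NaH, DMF) is C-alkylated with F7 to give the keto ester F8. Pyridinium p-toluenesulfonate in methanol then removes the triethylsilyl group, and the freed hydroxy keto ester 20 closes to the hemiketal and loses water to give 22, with no alkoxide next to the tertiary silyl ether and no strong acid.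

## Further compounds

F1 | step 14 | methyl trimethylsilyl ketene acetal of 22, (5S)-3-[methoxy(trimethylsilyloxy)methylidene]-2-methylidene-5-substituted oxolane | C/C(=C\CC[C@](C)(O[Si](C)(C)C(C)(C)C)[C@@H]1CC(=C(OC)O[Si](C)(C)C)C(=C)O1)CC/C=C(\C)CO[Si](c1ccccc1)(c1ccccc1)C(C)(C)C
F2 | step 14 | Diels–Alder adduct, allyl (2S)-4-methoxy-4-(trimethylsilyloxy)-2-substituted 2,3,4,5,6,7-hexahydro-1-benzofuran-5-carboxylate | C/C(=C\CC[C@](C)(O[Si](C)(C)C(C)(C)C)[C@@H]1CC2=C(CCC(C(=O)OCC=C)C2(OC)O[Si](C)(C)C)O1)CC/C=C(\C)CO[Si](c1ccccc1)(c1ccccc1)C(C)(C)C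
F3 | step 16 | C5-epimeric mixture of the 5-hydroxy ketone (30 and its 5S epimer) | C/C(=C\CC[C@](C)(O[Si](C)(C)C(C)(C)C)[C@@H]1CC2=C(CCC(O)C2=O)O1)CC/C=C(\C)CO[Si](c1ccccc1)(c1ccccc1)C(C)(C)C
F4 | step 16 | (2S,5R)-5-acetoxy ketone, acetate of 30 | C/C(=C\CC[C@](C)(O[Si](C)(C)C(C)(C)C)[C@@H]1CC2=C(CC[C@@H](OC(C)=O)C2=O)O1)CC/C=C(\C)CO[Si](c1ccccc1)(c1ccccc1)C(C)(C)C
F5 | step 16 | (2S,5S)-5-hydroxy ketone, C5 epimer of 30 | C/C(=C\CC[C@](C)(O[Si](C)(C)C(C)(C)C)[C@@H]1CC2=C(CC[C@H](O)C2=O)O1)CC/C=C(\C)CO[Si](c1ccccc1)(c1ccccc1)C(C)(C)C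
F6 | step 13 | (2R,3S,6E,10E)-3-[(tert-butyldimethylsilyl)oxy]-12-[(tert-butyldiphenylsilyl)oxy]-1-iodo-3,7,11-trimethyldodeca-6,10-dien-2-ol | C/C(=C\CC[C@](C)(O[Si](C)(C)C(C)(C)C)[C@@H](O)CI)CC/C=C(\C)CO[Si](c1ccccc1)(c1ccccc1)C(C)(C)C
F7 | step 13 | triethylsilyl ether of F6 | C/C(=C\CC[C@](C)(O[Si](C)(C)C(C)(C)C)[C@@H](O[Si](CC)(CC)CC)CI)CC/C=C(\C)CO[Si](c1ccccc1)(c1ccccc1)C(C)(C)C
F8 | step 13 | methyl (4S,5S,8E,12E)-2-acetyl-5-[(tert-butyldimethylsilyl)oxy]-14-[(tert-butyldiphenylsilyl)oxy]-5,9,13-trimethyl-4-[(triethylsilyl)oxy]tetradeca-8,12-dienoate | C/C(=C\CC[C@](C)(O[Si](C)(C)C(C)(C)C)[C@@H](O[Si](CC)(CC)CC)CC(C(C)=O)C(=O)OC)CC/C=C(\C)CO[Si](c1ccccc1)(c1ccccc1)C(C)(C)C
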